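## Retrosynthetic overview

1. Chroman numbering is used: O1, C2 (CMe2), C3 (CHOH), C4 (CH2), benzene carbons C4a–C8a. The last disconnection is the CH2 bridge between C8 and C3 of the pyranone ring: a three-component Mannich/Michael union of pyranone 5, CH2=NMe2+ I− and the free acylphloroglucinol chromanol 13, whose only unsubstituted ring carbon is C8.
2. The dihydropyran ring is disconnected at O1–C2. Its precursor is the achiral prenyl arene 10; the C2=C3 alkene is converted by catalyst-controlled oxygen transfer into a C2–C3 oxirane, which is closed 6-endo in the same flask.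
3. Enabling feature: C2 is a fully substituted (gem-dimethyl) carbon next to the carbinol carbon C3. A C2–C3 oxirane therefore holds the only stereocentre (its CH, never broken) and a tertiary terminus that the oxygen para to the acetyl group on the benzene ring reaches through a six-membered transition state. The two oxygens ortho to the acetyl group are muted as benzyl ethers; the para oxygen is masked as an acid-labile MOM acetal.
4. Arene 10 comes from 2,4,6-trihydroxyacetophenone by C-prenylation, para-selective MOM protection and ortho-benzylation. Pyranone 5 comes from methyl 3-oxopentanoate by dianion acylation and lactonisation.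
5. Ring order: pyranone ring (step 2, separate branch); benzene ring bought; dihydropyran ring (step 6); the two halves are joined last (step 8).

Key step: step 6

Remark: pyranone 5 is assumed not to be a stock chemical and is therefore made in steps 1–2; the D-fructose-derived Shi ketone is taken as a commercial organocatalyst.

## Route

Step 1
Reactants: 1 methyl 3-oxopentanoate; 2 N-methoxy-N-methylpropanamide
Product: 4 methyl 4-methyl-3,5-dioxoheptanoate, via dilithium dienolate 3 (not isolated)
Conditions: LiN(iPr)2 (2.3 equiv), THF, −78 → 0 °C; then 2 (1.1 equiv), −78 → 0 °C; aq. HCl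
Reagents that add atoms: none
Why: γ-Acylation of a β-keto ester dianion (Claisen-type condensation): dienolate 3 reacts at its terminal, more basic carbon and the Weinreb amide stops at the chelated tetrahedral adduct, so the 3,5-diketo ester is released only on work-up, and the new CH(CH3) centre is epimerisable and becomes sp2 in step 2.

Step 2
Reactants: 4 methyl 4-methyl-3,5-dioxoheptanoate
Product: 5 6-ethyl-4-hydroxy-5-methyl-2H-pyran-2-one
Conditions: DBU (1.2 equiv), toluene, 110 °C; aq. HCl work-up
Reagents that add atoms: none
Why: Base-mediated enol-lactonisation of a 3,5-dioxo ester (O-acylation of the C5 enolate oxygen by the methyl ester, then tautomerisation) is the standard entry to 6-alkyl-4-hydroxy-2-pyranones and is driven by formation of the conjugated, acidic pyranone.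

Step 3
Reactants: 6 1-(2,4,6-trihydroxyphenyl)ethan-1-one; 7 1-bromo-3-methylbut-2-ene
Product: 8 1-[2,4,6-trihydroxy-3-(3-methylbut-2-en-1-yl)phenyl]ethan-1-one
Conditions: DBU (1.0 equiv), THF, 0 °C → rt
Reagents that add atoms: none
Why: Base-mediated C-alkylation of an acylphloroglucinol by an allylic bromide: the phenoxide of 6 reacts as a vinylogous enolate at a ring carbon, the two free ring carbons are equivalent so only one mono-C-prenyl isomer exists, and one equivalent of each reagent limits double alkylation.

Step 4
Reactants: 8 1-[2,4,6-trihydroxy-3-(3-methylbut-2-en-1-yl)phenyl]ethan-1-one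
Product: 9 1-[2,6-dihydroxy-4-(methoxymethoxy)-3-(3-methylbut-2-en-1-yl)phenyl]ethan-1-one
Conditions: MOMCl (1.05 equiv), iPr2NEt (1.2 equiv), CH2Cl2, 0 °C
Reagents that add atoms: chloromethyl methyl ether (MOMCl), COCCl
Why: Site-selective O-alkylation (acetal formation): the hydroxyl para to the acetyl group is the most acidic of the three and is not flanked by the carbonyl, so with one equivalent of MOMCl and an amine base its phenoxide should be formed and trapped first, as is usual for 2,4,6-trihydroxyacetophenones.

Step 5
Reactants: 9 1-[2,6-dihydroxy-4-(methoxymethoxy)-3-(3-methylbut-2-en-1-yl)phenyl]ethan-1-one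
Product: 10 1-[2,6-bis(benzyloxy)-4-(methoxymethoxy)-3-(3-methylbut-2-en-1-yl)phenyl]ethan-1-one
Conditions: BnBr (2.5 equiv), K2CO3 (3 equiv), DMF, 60 °C
Reagents that add atoms: benzyl bromide, BrCc1ccccc1
Why: Williamson etherification: the two remaining ortho hydroxyls are benzylated with K2CO3 in warm DMF, the MOM acetal and the alkene being inert to base, which leaves the MOM-masked para oxygen as the only oxygen that the acid of step 6 can use for ring closure.

Step 6
Reactants: 10 1-[2,6-bis(benzyloxy)-4-(methoxymethoxy)-3-(3-methylbut-2-en-1-yl)phenyl]ethan-1-one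
Product: 12 1-[(3R)-5,7-bis(benzyloxy)-3-hydroxy-2,2-dimethyl-3,4-dihydro-2H-chromen-6-yl]ethan-1-one, via (R)-epoxide 11 (not isolated)
Conditions: D-fructose-derived Shi ketone (0.3 equiv), KHSO5 (Oxone, 2KHSO5·KHSO4·K2SO4, 1.4 equiv), K2CO3, Bu4NHSO4 (cat.), MeCN–CH2(OMe)2/aq. Na2B4O7–Na2EDTA buffer (pH 10.5), 0 °C; extractive solvent switch (crude 11 not purified); then CSA (0.3 equiv), MeOH (3 equiv), CH2Cl2, 0 °C → rt
Reagents that add atoms: potassium peroxymonosulfate (KHSO5, the active salt of Oxone), [K+].[O-]S(=O)(=O)OO
Why: The dioxirane generated from the D-fructose-derived ketone and KHSO5 transfers one oxygen atom to the trisubstituted alkene through a spiro transition state and should give the R oxirane 11 (catalyst control, as the substrate has no stereocentre), the benzyl ethers, the MOM acetal and the aryl ketone being inert at pH 10.5 and 0 °C. In the acid stage the protonated oxirane is opened at its tertiary carbon C2 by the oxygen para to the acetyl group, either after acid cleavage of the MOM acetal or directly by the acetal-bearing oxygen with expulsion of the methoxymethyl cation (trapped by methanol), so that two nucleophilic atoms, the phenolic oxygen and the alkene carbon, are joined by oxidative umpolung of C2 and release of oxirane strain. The closest known reaction type is the Shi epoxidation of ortho-prenyl phenol derivatives followed by acid-mediated epoxide-opening cycloetherification to 3-hydroxy-2,2-dimethylchromans. The dihydropyran ring closes in the 6-endo-tet mode, with inversion at the non-stereogenic carbon C2. The only stereocentre, C3, is the oxirane CH, whose C–O bond is not broken, so the R configuration fixed by the catalyst is carried into 12 unchanged. The step needs 6-endo over 5-exo opening, secured by the tertiary (gem-dimethyl) terminus under Brønsted acid in a non-nucleophilic medium, and closure by the para rather than an ortho oxygen, secured because the ortho oxygens are benzyl ethers that cannot shed their substituent under these conditions while the MOM acetal can.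

Step 7
Reactants: 12 1-[(3R)-5,7-bis(benzyloxy)-3-hydroxy-2,2-dimethyl-3,4-dihydro-2H-chromen-6-yl]ethan-1-one
Product: 13 1-[(3R)-3,5,7-trihydroxy-2,2-dimethyl-3,4-dihydro-2H-chromen-6-yl]ethan-1-one
Conditions: H2 (1 atm), 10% Pd/C, EtOAc–MeOH, rt
Reagents that add atoms: none
Why: Catalytic hydrogenolysis of aryl benzyl ethers over Pd/C under neutral conditions cleaves only the two O–CH2Ph bonds, while the tertiary alkyl aryl ether of the dihydropyran ring, the secondary alcohol, the aryl ketone and the C3 stereocentre (no bond to it is touched) are retained.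

Step 8
Reactants: 13 1-[(3R)-3,5,7-trihydroxy-2,2-dimethyl-3,4-dihydro-2H-chromen-6-yl]ethan-1-one; 5 6-ethyl-4-hydroxy-5-methyl-2H-pyran-2-one
Product: 16 3-{[(3R)-6-acetyl-3,5,7-trihydroxy-2,2-dimethyl-3,4-dihydro-2H-chromen-8-yl]methyl}-6-ethyl-4-hydroxy-5-methyl-2H-pyran-2-one, via Mannich base 14 (not isolated), via methylidene-pyrandione 15 (not isolated)
Conditions: 5, CH2=NMe2+ I− (1.05 equiv), MeCN, rt; then 13 (1.0 equiv), 60 °C
Reagents that add atoms: N,N-dimethylmethylideneammonium iodide (Eschenmoser's salt), C=[N+](C)C.[I-]
Why: Mannich reaction of the pyranone at C3 and thermal loss of dimethylamine give the methylidene-pyrandione 15, a quinone-methide-like Michael acceptor, which is attacked by the only unsubstituted, phloroglucinol-type ring carbon (C8) of 13 in a Friedel–Crafts-type conjugate addition with re-aromatisation (three-component Mannich/Michael coupling of the kind used for methylene-bridged pyranone–acylphloroglucinols), no stereocentre being formed and C3 being remote.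

## Compound list

1 | methyl 3-oxopentanoate | CCC(=O)CC(=O)OC | starting material
2 | N-methoxy-N-methylpropanamide | CCC(=O)N(C)OC | starting material
3 | dilithium 1-methoxypenta-1,3-diene-1,3-diolate (dianion of 1) | [Li+].[Li+].CC=C([O-])C=C([O-])OC | intermediate (not isolated)
4 | methyl 4-methyl-3,5-dioxoheptanoate | CCC(=O)C(C)C(=O)CC(=O)OC | intermediate
5 | 6-ethyl-4-hydroxy-5-methyl-2H-pyran-2-one | CCc1oc(=O)cc(O)c1C | intermediate
6 | 1-(2,4,6-trihydroxyphenyl)ethan-1-one | CC(=O)c1c(O)cc(O)cc1O | starting material
7 | 1-bromo-3-methylbut-2-ene | CC(C)=CCBr | starting material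
8 | 1-[2,4,6-trihydroxy-3-(3-methylbut-2-en-1-yl)phenyl]ethan-1-one | CC(=O)c1c(O)cc(O)c(CC=C(C)C)c1O | intermediate
9 | 1-[2,6-dihydroxy-4-(methoxymethoxy)-3-(3-methylbut-2-en-1-yl)phenyl]ethan-1-one | CC(=O)c1c(O)cc(OCOC)c(CC=C(C)C)c1O | intermediate
10 | 1-[2,6-bis(benzyloxy)-4-(methoxymethoxy)-3-(3-methylbut-2-en-1-yl)phenyl]ethan-1-one | CC(=O)c1c(OCc2ccccc2)cc(OCOC)c(CC=C(C)C)c1OCc1ccccc1 | intermediate
11 | 1-[2,6-bis(benzyloxy)-3-{[(2R)-3,3-dimethyloxiran-2-yl]methyl}-4-(methoxymethoxy)phenyl]ethan-1-one | CC(=O)c1c(OCc2ccccc2)cc(OCOC)c(C[C@H]3OC3(C)C)c1OCc1ccccc1 | intermediate (not isolated)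
12 | 1-[(3R)-5,7-bis(benzyloxy)-3-hydroxy-2,2-dimethyl-3,4-dihydro-2H-chromen-6-yl]ethan-1-one | CC(=O)c1c(OCc2ccccc2)cc3OC(C)(C)[C@H](O)Cc3c1OCc1ccccc1 | intermediate
13 | 1-[(3R)-3,5,7-trihydroxy-2,2-dimethyl-3,4-dihydro-2H-chromen-6-yl]ethan-1-one | CC(=O)c1c(O)cc2OC(C)(C)[C@H](O)Cc2c1O | intermediate
14 | 3-[(dimethylamino)methyl]-6-ethyl-4-hydroxy-5-methyl-2H-pyran-2-one | CCc1oc(=O)c(CN(C)C)c(O)c1C | intermediate (not isolated)
15 | 6-ethyl-5-methyl-3-methylidene-2H-pyran-2,4(3H)-dione | CCC1=C(C)C(=O)C(=C)C(=O)O1 | intermediate (not isolated)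
16 | 3-{[(3R)-6-acetyl-3,5,7-trihydroxy-2,2-dimethyl-3,4-dihydro-2H-chromen-8-yl]methyl}-6-ethyl-4-hydroxy-5-methyl-2H-pyran-2-one | CCc1oc(=O)c(Cc2c(O)c(C(C)=O)c(O)c3c2OC(C)(C)[C@H](O)C3)c(O)c1C | target

## Step count and risks

Total steps: 8. Longest linear sequence: 6 (steps 3–8, from 2,4,6-trihydroxyacetophenone); the pyranone branch is 2 steps and enters at step 8.

**Step 6 (key step).** In the acid stage the activated oxirane may be diverted into 5-exo closure, a 1,2-hydride shift to the ketone, or capture by methanol before the masked oxygen closes. The oxygen transfer may also show incomplete facial selectivity. The fallback sets out from 10 and returns at 13. It closes the same O1–C2 bond at the alkene oxidation level and sets the stereocentre afterwards. Acid hydrolysis of the MOM acetal of 10 (3 M HCl, MeOH–THF, 40 °C) should give the phenol 1-[2,6-bis(benzyloxy)-4-hydroxy-3-(3-methylbut-2-en-1-yl)phenyl]ethan-1-one F1. Dehydrogenation with DDQ (benzene, 80 °C) should generate the ortho-quinone methide, whose oxa-6π electrocyclisation gives the chromene 1-[5,7-bis(benzyloxy)-2,2-dimethyl-2H-chromen-6-yl]ethan-1-one F2; again only the para oxygen is free. Jacobsen–Katsuki epoxidation with the (R,R)-(salen)MnCl catalyst and NaOCl (4-phenylpyridine N-oxide, CH2Cl2, 0 °C) should give the cis-epoxide 1-[(3R,4R)-5,7-bis(benzyloxy)-3,4-epoxy-2,2-dimethyl-3,4-dihydro-2H-chromen-6-yl]ethan-1-one F3. Hydrogenolysis (H2, Pd/C, EtOAc) should then cleave the benzylic C4–O bond and both benzyl ethers and give 13 with C3 unchanged.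

**Step 8.** The methylidene-pyrandione 15 may be captured by a second molecule of 5 (methylene-bis-pyranone formation) or by oxygen instead of C8. The fallback sets out from 13 and returns at 16, with the roles of the partners reversed. Mannich reaction of 13 alone with CH2=NMe2+ I− (MeCN, rt; NaHCO3 work-up) should give 1-[(3R)-8-[(dimethylamino)methyl]-3,5,7-trihydroxy-2,2-dimethyl-3,4-dihydro-2H-chromen-6-yl]ethan-1-one F4. On heating with 5 (dioxane, 100 °C) this should lose dimethylamine to an ortho-quinone methide on the chroman side, which is trapped at C3 of the pyranone to give 16.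

**Step 4.** Site selectivity may be lost (acetalisation of the ortho hydroxyl at C6, or double acetalisation), because in 8 the para hydroxyl is flanked by the prenyl chain. The fallback sets out from 6 and returns at 9, with the order of the two bond formations inverted. Mono-acetalisation of the symmetric triol 6 (MOMCl 1.0 equiv, iPr2NEt, CH2Cl2, 0 °C), where the para hydroxyl is unhindered, should give 1-[2,6-dihydroxy-4-(methoxymethoxy)phenyl]ethan-1-one F5, whose two free ring carbons are equivalent. C-prenylation with 7 (DBU, THF, 0 °C → rt) should then give 9.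

## Further compounds

F1 | step 6 | 1-[2,6-bis(benzyloxy)-4-hydroxy-3-(3-methylbut-2-en-1-yl)phenyl]ethan-1-one | CC(=O)c1c(OCc2ccccc2)cc(O)c(CC=C(C)C)c1OCc1ccccc1
F2 | step 6 | 1-[5,7-bis(benzyloxy)-2,2-dimethyl-2H-chromen-6-yl]ethan-1-one | CC(=O)c1c(OCc2ccccc2)cc3OC(C)(C)C=Cc3c1OCc1ccccc1
F3 | step 6 | 1-[(3R,4R)-5,7-bis(benzyloxy)-3,4-epoxy-2,2-dimethyl-3,4-dihydro-2H-chromen-6-yl]ethan-1-one | CC(=O)c1c(OCc2ccccc2)cc3OC(C)(C)[C@@H]4O[C@@H]4c3c1OCc1ccccc1
F4 | step 8 | 1-[(3R)-8-[(dimethylamino)methyl]-3,5,7-trihydroxy-2,2-dimethyl-3,4-dihydro-2H-chromen-6-yl]ethan-1-one | CC(=O)c1c(O)c(CN(C)C)c2OC(C)(C)[C@H](O)Cc2c1O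
F5 | step 4 | 1-[2,6-dihydroxy-4-(methoxymethoxy)phenyl]ethan-1-one | CC(=O)c1c(O)cc(OCOC)cc1O
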